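## Retrosynthetic overview

1. Locants: butenolide ring O1–C2(=O)–C3(Me)=C4(O‑acyl)–C5; side chain C6H= (exocyclic) and C7 (S, methyl‑bearing); acyl chain C1'–C16'. The C5=C6 bond is E (C7 trans to O1, cis to C4). This is expected to be the more crowded geometry, so it must be made stereospecifically and handled gently afterwards.
2. Last disconnection: C3'–C4' of the hexadecanoyl chain. This leads back to a tridecyl radical (from the N‑acyloxyphthalimide of tetradecanoic acid, with loss of CO2) and the O4‑acrylate of the complete C25 tetronic acid. The union is a decarboxylative Giese reaction of a C13 and a C28 fragment, uses no protecting groups and gives the target directly.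
3. Enabling feature: C3' lies β to the ester carbonyl C1', and C1' sits on O4 of the butenolide ring, inside the vinylogous anhydride O=C1'–O4–C4=C3–C2=O. With C4'–C16' removed, C2'=C3' is the only terminal C=C and the most electron‑poor one. C5=C6, the two chain alkenes and the furan ring are substituted or electron‑rich. The acrylate also blocks the dione tautomer through which the free acid could lose its E geometry.
4. The acrylate comes from fluoride unmasking and O‑acryloylation of the E‑alkylidene 4‑O‑TMSE tetronate. That compound comes from anti‑selective dehydration of the lk aldol, made from the C5‑lithiated 3‑methyltetronate and the C20 aldehyde. The aldehyde comes from farnesyl chloride and 3‑furylmethyl Grignard, followed by terminal allylic oxidation, OH‑directed asymmetric hydrogenation (sets C7) and oxidation.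
5. Rings: no ring is closed in the route. The furan ring is bought with furan‑3‑ylmethanol and the butenolide ring with 3‑methyltetronic acid, and the two are joined in the aldol step.

Key step: step 11

Assumption: the sense of induction in step 4 is extrapolated from the hydrogenation of geraniol with the same catalyst family (same face of the CH2OH‑bearing alkene carbon). If the 2‑methyl substitution pattern responds the other way, the (R)‑ligand is used.

## Route

Step 1
Reactants: 1 furan-3-ylmethanol
Product: 2 3-(chloromethyl)furan
Conditions: SOCl2, pyridine, Et2O, 0 °C; used promptly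
Reagents that add atoms: thionyl chloride, O=S(Cl)Cl
Why: Deoxychlorination of a primary furylmethyl alcohol through its chlorosulfite (SN2 by chloride) should be clean because pyridine scavenges HCl and so protects the acid-sensitive furan; no stereocentre is involved.

Step 2
Reactants: 2 3-(chloromethyl)furan; 3 (2E,6E)-farnesyl chloride
Product: 5 3-[(3E,7E)-4,8,12-trimethyltrideca-3,7,11-trien-1-yl]furan, via furan-3-ylmethylmagnesium chloride 4 (not isolated)
Conditions: Mg, THF, 0 °C; then 3, Li2CuCl4 (cat.), THF, −10 to 0 °C
Reagents that add atoms: none
Why: Li2CuCl4-catalysed Grignard–allyl halide cross-coupling: the cuprate formed in THF should displace the primary allylic chloride at its α-carbon (SN2 rather than SN2') with retention of both E alkenes, and copper catalysis should also suppress coupling of the furylmethyl nucleophile through ring carbon C2.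

Step 3
Reactants: 5 3-[(3E,7E)-4,8,12-trimethyltrideca-3,7,11-trien-1-yl]furan
Product: 6 (2E,6E,10E)-13-(furan-3-yl)-2,6,10-trimethyltrideca-2,6,10-trien-1-ol
Conditions: SeO2 (cat.), t-BuOOH, salicylic acid (cat.), CH2Cl2, 0 °C; stopped at partial conversion, 5 recycled
Reagents that add atoms: tert-butyl hydroperoxide, CC(C)(C)OO (oxygen relayed by the catalytic SeO2)
Why: Selenium dioxide allylic oxidation (Riley type, ene reaction then [2,3]-sigmatropic shift) should pick the terminal isopropylidene group as the least hindered and most nucleophilic alkene and, by the usual rule, its E-methyl group, which fixes the E geometry of the new allylic alcohol, while the furan offers no ene pathway.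

Step 4
Reactants: 6 (2E,6E,10E)-13-(furan-3-yl)-2,6,10-trimethyltrideca-2,6,10-trien-1-ol
Product: 7 (2S,6E,10E)-13-(furan-3-yl)-2,6,10-trimethyltrideca-6,10-dien-1-ol
Conditions: Ru(OAc)2[(S)-BINAP] (cat.), H2 (ca. 100 atm), MeOH, rt
Reagents that add atoms: none
Why: Hydroxyl-directed Ru–BINAP asymmetric hydrogenation (Noyori type) should reduce only the alkene that can bind through the allylic OH, leaving the two remote trisubstituted alkenes and the furan untouched, and the new stereocentre (later C7) is set as S by ligand-controlled delivery of H2 to one face of the geometrically pure E alkene.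

Step 5
Reactants: 7 (2S,6E,10E)-13-(furan-3-yl)-2,6,10-trimethyltrideca-6,10-dien-1-ol
Product: 8 (2S,6E,10E)-13-(furan-3-yl)-2,6,10-trimethyltrideca-6,10-dienal
Conditions: PhI(OAc)2, TEMPO (cat.), CH2Cl2, 0 °C to rt; used without storage
Reagents that add atoms: none
Why: TEMPO/PhI(OAc)2 oxoammonium oxidation stops at the aldehyde under nearly neutral, metal-free conditions, so the furan, the alkenes and the epimerisable α-stereocentre should survive.

Step 6
Reactants: 9 3-methyltetronic acid (4-hydroxy-3-methylfuran-2(5H)-one)
Product: 10 3-methyl-4-[2-(trimethylsilyl)ethoxy]furan-2(5H)-one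
Conditions: Me3SiCH2CH2OH, PPh3, DIAD, THF, 0 °C to rt
Reagents that add atoms: 2-(trimethylsilyl)ethanol, C[Si](C)(C)CCO
Why: Mitsunobu O-alkylation: the acidic tetronic acid protonates the betaine and its ambident anion should attack the activated primary alcohol through O4, giving a vinylogous TMSE ester that later falls off with fluoride under non-acidic conditions.

Step 7
Reactants: 10 3-methyl-4-[2-(trimethylsilyl)ethoxy]furan-2(5H)-one; 8 (2S,6E,10E)-13-(furan-3-yl)-2,6,10-trimethyltrideca-6,10-dienal
Product: 12 (5R)-5-[(1R,2S,6E,10E)-13-(furan-3-yl)-1-hydroxy-2,6,10-trimethyltrideca-6,10-dien-1-yl]-3-methyl-4-[2-(trimethylsilyl)ethoxy]furan-2(5H)-one, via C5-lithiated tetronate 11 (not isolated)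
Conditions: LDA, THF, −78 °C; then 8, −78 °C; AcOH quench at −78 °C; chromatographic separation of the lk isomer
Reagents that add atoms: none
Why: Vinylogous aldol addition of the lithium furanolate, which can react only at C5 because C3 is blocked by methyl; the aldehyde face is governed by Felkin–Anh control from C7 (6R expected), the 5,6-relation is the weak point and the lk (5R,6R, erythro) isomer is isolated by chromatography, both new centres being sacrificial so that only their relative configuration matters (a 5S,6S companion would converge to the same alkene in step 8).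

Step 8
Reactants: 12 lk aldol (5R,6R,7S)
Product: 13 (5E)-5-[(2S,6E,10E)-13-(furan-3-yl)-2,6,10-trimethyltrideca-6,10-dien-1-ylidene]-3-methyl-4-[2-(trimethylsilyl)ethoxy]furan-2(5H)-one
Conditions: PPh3, DEAD, toluene/THF, 0 °C to rt, dark
Reagents that add atoms: none
Why: Mitsunobu-type anti-selective dehydration, the reaction type known for γ-(α-hydroxyalkyl)butenolides: the C6 hydroxyl becomes an oxyphosphonium leaving group under essentially neutral conditions and the hydrazide base removes H5 in an antiperiplanar E2 process, so the lk relation of 12 is translated into the E alkene (C7 cis to C4, H6 cis to O1) while C7 is untouched.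

Step 9
Reactants: 13 (5E)-alkylidene 4-O-TMSE tetronate
Product: 15 O4-acrylate (prop-2-enoate) of (5E)-5-[(2S,6E,10E)-13-(furan-3-yl)-2,6,10-trimethyltrideca-6,10-dien-1-ylidene]-4-hydroxy-3-methylfuran-2(5H)-one, via tetrabutylammonium tetronate 14 (not isolated)
Conditions: TBAF (THF, dried over 4 Å MS), 0 °C; then acryloyl chloride, −78 to −20 °C; rapid filtration through neutral silica, dark
Reagents that add atoms: acryloyl chloride, C=CC(=O)Cl
Why: Fluoride attack at silicon triggers β-fragmentation of the vinylogous TMSE ester, and the tetronate anion, whose charge is not delocalised into C5=C6 and which should therefore hold its E geometry, is O-acylated at O4 by the hard acyl chloride (C3 is blocked by methyl) before the isomerisation-prone free acid is ever formed.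

Step 10
Reactants: 16 tetradecanoyl (myristoyl) chloride
Product: 17 1,3-dioxoisoindolin-2-yl tetradecanoate (N-(tetradecanoyloxy)phthalimide)
Conditions: N-hydroxyphthalimide, Et3N, CH2Cl2, 0 °C to rt
Reagents that add atoms: N-hydroxyphthalimide, O=C1c2ccccc2C(=O)N1O
Why: Simple O-acylation of N-hydroxyphthalimide by the acid chloride gives the bench-stable redox-active ester that stores the tridecyl radical.

Step 11
Reactants: 15 O4-acrylate; 17 N-(tetradecanoyloxy)phthalimide
Product: 18 target, O4-hexadecanoate of (5E)-5-[(2S,6E,10E)-13-(furan-3-yl)-2,6,10-trimethyltrideca-6,10-dien-1-ylidene]-4-hydroxy-3-methylfuran-2(5H)-one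
Conditions: Ru(bpy)3(PF6)2 (cat.), Hantzsch ester (excess), 17 (excess, in portions), degassed CH2Cl2, blue LEDs (450 nm), 15–20 °C, Ar
Reagents that add atoms: none
Why: Ru(I), formed by reductive quenching of photoexcited Ru(II) with the Hantzsch ester, transfers one electron to 17, whose radical anion loses phthalimide anion and CO2 to give the nucleophilic primary tridecyl radical; this adds to the unsubstituted terminus C3' of the acrylate of 15 (new C3'–C4' bond) and the electrophilic C2' radical is capped by hydrogen-atom transfer from the Hantzsch ester or its radical cation, which also protonates the phthalimide anion. The closest known reaction type is the decarboxylative Giese reaction of N-acyloxyphthalimides with alkyl and aryl acrylates under Ru(bpy)3/Hantzsch ester photoredox conditions. No ring is closed and no stereocentre is created; C7 and the three stereodefined C=C bonds are only carried through. The step needs site selectivity among seven C=C units: polarity matching and sterics direct the radical to C2'=C3', the only terminal alkene and, as part of the vinylogous anhydride on O4, the most electron-poor one, whereas C6 of the dienyl lactone is shielded by the branched C7 and deactivated by O1, and the chain alkenes and the furan are electron-rich. It also needs integrity of C7 and of the E geometry: the s-trans (Z) ester conformation holds the C2' radical away from the allylic C7–H, so 1,7-hydrogen transfer should not compete with capture by excess Hantzsch ester, and the low triplet energy of the ruthenium sensitiser together with 450 nm light, which the dienyl lactone does not absorb, should leave C5=C6 unisomerised. The medium is free of base, nucleophile and oxygen, which should spare the acyl-transfer-prone enol ester and the singlet-oxygen-sensitive furan.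

## Compound list

1 | furan-3-ylmethanol | OCc1ccoc1 | starting material
2 | 3-(chloromethyl)furan | ClCc1ccoc1 | intermediate
3 | (2E,6E)-farnesyl chloride | CC(C)=CCC/C(C)=C/CC/C(C)=C/CCl | starting material
4 | furan-3-ylmethylmagnesium chloride | Cl[Mg]Cc1ccoc1 | intermediate (not isolated)
5 | 3-[(3E,7E)-4,8,12-trimethyltrideca-3,7,11-trien-1-yl]furan | CC(C)=CCC/C(C)=C/CC/C(C)=C/CCc1ccoc1 | intermediate
6 | (2E,6E,10E)-13-(furan-3-yl)-2,6,10-trimethyltrideca-2,6,10-trien-1-ol | OC/C(C)=C/CC/C(C)=C/CC/C(C)=C/CCc1ccoc1 | intermediate
7 | (2S,6E,10E)-13-(furan-3-yl)-2,6,10-trimethyltrideca-6,10-dien-1-ol | OC[C@@H](C)CCC/C(C)=C/CC/C(C)=C/CCc1ccoc1 | intermediate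
8 | (2S,6E,10E)-13-(furan-3-yl)-2,6,10-trimethyltrideca-6,10-dienal | O=C[C@@H](C)CCC/C(C)=C/CC/C(C)=C/CCc1ccoc1 | intermediate
9 | 3-methyltetronic acid | CC1=C(O)COC1=O | starting material
10 | 3-methyl-4-[2-(trimethylsilyl)ethoxy]furan-2(5H)-one | CC1=C(OCC[Si](C)(C)C)COC1=O | intermediate
11 | lithium 3-methyl-4-[2-(trimethylsilyl)ethoxy]furan-2-olate (C5-lithiated tetronate) | [Li+].[O-]c1occ(OCC[Si](C)(C)C)c1C | intermediate (not isolated)
12 | lk aldol, (5R,6R,7S) | C[Si](C)(C)CCOC1=C(C)C(=O)O[C@@H]1[C@H](O)[C@@H](C)CCC/C(C)=C/CC/C(C)=C/CCc1ccoc1 | intermediate
13 | (5E)-alkylidene 4-O-TMSE tetronate | C[Si](C)(C)CCOC1=C(C)C(=O)O/C1=C/[C@@H](C)CCC/C(C)=C/CC/C(C)=C/CCc1ccoc1 | intermediate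
14 | tetrabutylammonium (5E)-tetronate | CCCC[N+](CCCC)(CCCC)CCCC.[O-]C1=C(C)C(=O)O/C1=C/[C@@H](C)CCC/C(C)=C/CC/C(C)=C/CCc1ccoc1 | intermediate (not isolated)
15 | (5E)-tetronate O4-acrylate | C=CC(=O)OC1=C(C)C(=O)O/C1=C/[C@@H](C)CCC/C(C)=C/CC/C(C)=C/CCc1ccoc1 | intermediate
16 | tetradecanoyl chloride | CCCCCCCCCCCCCC(=O)Cl | starting material
17 | N-(tetradecanoyloxy)phthalimide | CCCCCCCCCCCCCC(=O)ON1C(=O)c2ccccc2C1=O | intermediate
18 | target, (5E,7S)-tetronate O4-hexadecanoate | CCCCCCCCCCCCCCCC(=O)OC1=C(C)C(=O)O/C1=C/[C@@H](C)CCC/C(C)=C/CC/C(C)=C/CCc1ccoc1 | target

## Step count and risks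

Total step count: 11. Longest linear sequence: 9 steps (1, 2, 3, 4, 5, 7, 8, 9, 11).

**Step 8.**
- What may go wrong: the oxyphosphonium salt may not eliminate in the concerted anti mode. If C5 is deprotonated before the C6–O bond breaks, a planar furanolate forms. Rotation then erases the C5/C6 information and the elimination drains toward the less crowded geometry. Substitution at C6 by the hydrazide and loss of the C7 hydrogen are further leaks.
- Fallback (the geometry is corrected after the elimination, not during it): it sets out from 12, and the other aldol diastereomers of step 7 can be added. MsCl/Et3N gives the C6 mesylate F1. DBU converts it by E1cB into the (5Z)-alkylidene tetronate F2. Irradiation of a degassed solution (UV-A through Pyrex, or a triplet sensitiser) sets up a Z/E photostationary mixture. 13 is separated from this mixture by chromatography and the Z isomer is returned to the lamp. The fallback comes back to the route at 13.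

**Step 7.**
- What may go wrong: weak simple (lk/ul) diastereoselection of the lithium dienolate, retro-aldol equilibration on warming and base-induced epimerisation of 8 would each erode the supply of 12.
- Fallback (a different aldol manifold and a different elimination topology): it sets out from 10 and 8. TBSOTf/Et3N turns 10 into the 2-silyloxyfuran F3. Its BF3·OEt2-promoted vinylogous Mukaiyama aldol addition to 8 at −78 °C runs through an open transition state. For 2-silyloxyfurans this usually favours the ul (syn, threo) relation, so it should give the ul aldol F4. The Burgess reagent (toluene, rt to 50 °C) then dehydrates it by intramolecular syn-elimination, which translates ul into the same E alkene. The fallback comes back at 13 and bypasses 12.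

**Step 11.**
- What may go wrong: premature hydrogen transfer to the tridecyl radical (which leaves 15 unconsumed), oligomerisation of the acrylate, sensitised or radical-induced isomerisation of C5=C6, and acyl transfer from the vinylogous anhydride to phthalimide.
- Fallback (two-electron instead of one-electron construction of the same C3'–C4' bond, without light): it sets out from 15. 1-Bromotridecane and Mg give tridecylmagnesium bromide F5. CuI·2LiCl converts it at low temperature into tridecylcopper F6. This reagent adds 1,4 to 15 at −78 °C in the presence of Me3SiCl (silyl-accelerated organocopper conjugate addition). The enolate is trapped as the trimethylsilyl ketene acetal F7, so it cannot collapse to ketene and tetronate. A pH 7 buffer cleaves F7, and the fallback comes back at 18.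

## Further compounds

F1 | step 8 | C6 methanesulfonate of 12 | C[Si](C)(C)CCOC1=C(C)C(=O)O[C@@H]1[C@H](OS(C)(=O)=O)[C@@H](C)CCC/C(C)=C/CC/C(C)=C/CCc1ccoc1
F2 | step 8 | (5Z)-isomer of 13 | C[Si](C)(C)CCOC1=C(C)C(=O)O/C1=C\[C@@H](C)CCC/C(C)=C/CC/C(C)=C/CCc1ccoc1
F3 | step 7 | tert-butyl(dimethyl){[3-methyl-4-(2-trimethylsilylethoxy)furan-2-yl]oxy}silane | Cc1c(O[Si](C)(C)C(C)(C)C)occ1OCC[Si](C)(C)C
F4 | step 7 | ul aldol, (5S,6R,7S) diastereomer of 12 | C[Si](C)(C)CCOC1=C(C)C(=O)O[C@H]1[C@H](O)[C@@H](C)CCC/C(C)=C/CC/C(C)=C/CCc1ccoc1
F5 | step 11 | tridecylmagnesium bromide | CCCCCCCCCCCCC[Mg]Br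
F6 | step 11 | tridecylcopper | CCCCCCCCCCCCC[Cu]
F7 | step 11 | trimethylsilyl ketene acetal of 18 | CCCCCCCCCCCCCCC=C(O[Si](C)(C)C)OC1=C(C)C(=O)O/C1=C/[C@@H](C)CCC/C(C)=C/CC/C(C)=C/CCc1ccoc1
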